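**Retrosynthetic overview**
- Target = (13R)-9α,13:15,16-diepoxy-6β,19-dihydroxylabd-14-en-12-one. C1–C12 and C17–C20, the six stereocentres of rings A/B (C4, C5, C6, C8, C9, C10) and the 6β/19/9α oxygens map atom for atom onto the chiral-pool labdane (+)-marrubiin.
- Ring D (2,3-dihydrofuran) is cut last at O–C15: alkynol cycloisomerisation of an oxolan-3-one that carries C≡CH and CH2OH on C13. The C12 ketone comes from a 12-OH.
- Ring C (oxolane O9–C9–C11–C12–C13) is cut at O9–C13: one-pot asymmetric epoxidation and strain-release spirocyclisation of an acyclic (E)-enynol. The enabling feature is the C12–C13 oxirane whose fully substituted C13 (bearing C≡CH and CH2OH) lies four atoms from the tertiary 9α-OH, so only C13 can be attacked and the three-ring strain drives the closure.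
- The enynol comes from a C12 aldehyde (Wittig, Sonogashira, reduction). The aldehyde comes from marrubiin by excision of the furan carbons C13–C16 (furan → acid → lactone → ketene acetal ozonolysis).
- Ring order: rings A/B (from marrubiin) → ring C (step 8) → ring D (step 12).

Key step: step 8

Remark: labdane numbering (C1–C20) is used for all compounds; TBS = tert-butyldimethylsilyl, TES = triethylsilyl; (+)-marrubiin, the bromo ylide of step 5 and ethynyltrimethylsilane are taken as purchasable.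

**Step 1**
Reactants: 1 (+)-marrubiin (15,16-epoxy-9α-hydroxylabda-13(16),14-dien-19,6β-olide)
Product: 2 marrubenol (15,16-epoxylabda-13(16),14-diene-6β,9α,19-triol)
Conditions: LiAlH4, THF, 0 °C to reflux
Reagents that add atoms: none
Why: Hydride reduction of a lactone to a diol: LiAlH4 should open the hindered 19,6β-γ-lactone to the 6β,19-diol while the furan, the tertiary 9α-OH and all stereocentres stay untouched.

**Step 2**
Reactants: 2 marrubenol
Product: 3 6β,19-bis(tert-butyldimethylsilyloxy)-15,16-epoxylabda-13(16),14-dien-9α-ol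
Conditions: TBSOTf, 2,6-lutidine, CH2Cl2, −78 to 0 °C
Reagents that add atoms: tert-butyldimethylsilyl trifluoromethanesulfonate CC(C)(C)[Si](C)(C)OS(=O)(=O)C(F)(F)F
Why: Silyl ether formation with a silyl triflate: the primary 19-OH and the axial secondary 6β-OH should be silylated, while the tertiary 9α-OH, buried between the quaternary C10 and C8, is expected to stay free with a small excess of reagent at low temperature.

**Step 3**
Reactants: 3 6β,19-bis(tert-butyldimethylsilyloxy)-15,16-epoxylabda-13(16),14-dien-9α-ol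
Product: 5 6β,19-bis(TBSO)-9α-hydroxy-14,15,16-trinorlabdan-13-oic acid 13,9-lactone (spiro γ-lactone at C9; its carbonyl carbon is C13 of marrubiin), via hydroxy acid 4 (not isolated)
Conditions: RuCl3·xH2O (cat.), NaIO4, EtOAc/MeCN/H2O, 0 °C to rt; then PPTS (cat.), PhMe, 50 °C
Reagents that add atoms: sodium periodate [Na+].[O-]I(=O)(=O)=O (oxygen delivered through RuO4)
Why: Oxidative degradation of a furan to a carboxylic acid by catalytic RuO4 (the 3-furyl group as a masked carboxyl) followed by lactonisation: the electron-rich furan is consumed far faster than any C–H bond or silyl ether, and the γ-hydroxy acid closes on the tertiary 9α-oxygen, which ties up the 9-OH for the next step.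

**Step 4**
Reactants: 5 spiro γ-lactone
Product: 8 6β,19-bis(TBSO)-9α-hydroxy-13,14,15,16-tetranorlabdan-12-al, via ketene silyl acetal 6 (not isolated), via silyl carbonate aldehyde 7 (not isolated)
Conditions: LiN(i-Pr)2, THF, −78 °C; Me3SiCl, −78 °C to rt; then O3, CH2Cl2, −78 °C; Me2S; aq. NaHCO3
Reagents that add atoms: ozone [O-][O+]=O; chlorotrimethylsilane C[Si](C)(C)Cl (its atoms stay only in 6 and 7)
Why: Enolate O-silylation and enol ether ozonolysis: the ketene silyl acetal is cleaved at its electron-rich C12=C13 bond to the C12 aldehyde and a silyl carbonate on O9, which loses CO2 on bicarbonate work-up, so that the old C13 is excised and the 9α-OH is set free without touching C9.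

**Step 5**
Reactants: 8 6β,19-bis(TBSO)-9α-hydroxy-13,14,15,16-tetranorlabdan-12-al; 9 ethyl bromo(triphenyl-λ5-phosphanylidene)acetate
Product: 10 ethyl (12Z)-13-bromo-6β,19-bis(TBSO)-9α-hydroxy-14,15-dinorlabd-12-en-16-oate
Conditions: CH2Cl2, rt
Reagents that add atoms: none
Why: Wittig olefination with a stabilised α-bromo ylide: it should give mainly the (Z)-α-bromo enoate (C11 trans to the ester) under neutral conditions that do not provoke retro-aldol cleavage of the β-hydroxy aldehyde; the ylide carbon becomes C13 of the target.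

**Step 6**
Reactants: 10 (Z)-α-bromo enoate; 11 ethynyltrimethylsilane
Product: 12 ethyl (12E)-6β,19-bis(TBSO)-9α-hydroxy-15-(trimethylsilyl)labd-12-en-14-yn-16-oate
Conditions: Pd(PPh3)2Cl2 (cat.), CuI (cat.), Et3N, THF, rt
Reagents that add atoms: none
Why: Sonogashira coupling: the activated alkenyl bromide couples with the terminal alkyne with retention of the alkene geometry, which installs C14 and C15.

**Step 7**
Reactants: 12 enyne ester
Product: 14 (12E)-6β,19-bis(TBSO)labd-12-en-14-yne-9α,16-diol, via silylated enynol 13 (not isolated)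
Conditions: i-Bu2AlH, CH2Cl2, −78 °C; then K2CO3, MeOH, rt
Reagents that add atoms: none
Why: 1,2-Reduction of the conjugated ester by the aluminium hydride to the allylic alcohol followed by base-mediated protodesilylation of the alkyne: neither stage affects the alkene geometry or the silyl ethers.

**Step 8**
Reactants: 14 (12E)-6β,19-bis(TBSO)labd-12-en-14-yne-9α,16-diol
Product: 16 (12S,13R)-6β,19-bis(TBSO)-9α,13-epoxylabd-14-yne-12,16-diol, via epoxy alcohol 15 (not isolated)
Conditions: Ti(OiPr)4 (cat.), L-(+)-diethyl tartrate (cat.), t-BuOOH, 4 Å MS, CH2Cl2, −20 °C; then CSA (cat.), −20 to 0 °C, same flask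
Reagents that add atoms: tert-butyl hydroperoxide CC(C)(C)OO
Why: Titanium–tartrate-directed oxygen transfer from t-BuOOH to the C12=C13 bond (Sharpless asymmetric epoxidation) gives the (12S,13S)-oxirane 15, and the added acid then lets the tertiary 9α-OH open the activated oxirane at C13 with release of the three-ring strain. The closest known reaction types are the in-flask cyclisation of hydroxy epoxy alcohols formed under these epoxidation conditions and the acid-promoted 5-endo opening of 3,4-epoxy alcohols at a fully substituted oxirane carbon to give 2,2-disubstituted oxolan-3-ols. Ring C (O9, C9, C11, C12, C13) closes in the 5-endo epoxide-opening mode, the only alternative being a 4-exo attack at C12 that would give an oxetane. C12 and C13 are set by reagent control (L-(+)-tartrate, the same facial sense as (E)-2-hexen-1-ol to its (2S,3S)-epoxide), and C13 is then inverted by backside attack (13S in 15 to 13R in 16), so that the quaternary spiro centre does not depend on the remote decalin; C12 keeps its configuration and is erased later by oxidation. The step needs regioselective attack at C13 and a tight, SN2-like transition state: the four-atom tether lets O9 reach only C13, C13 is the fully substituted carbon whose C–O bond is loosened on protonation, and its ethynyl and oxymethyl substituents disfavour a free cation that could scramble C13 or trigger a hydride shift. Chemoselectivity comes from the allylic 16-OH, which directs titanium to the C12=C13 bond alone; the alkyne, the silyl ethers and the homoallylic 9-OH are not oxidised.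

**Step 9**
Reactants: 16 (12S,13R)-6β,19-bis(TBSO)-9α,13-epoxylabd-14-yne-12,16-diol
Product: 17 (12S,13R)-6β,19-bis(TBSO)-9α,13-epoxy-16-(triethylsilyloxy)labd-14-yn-12-ol
Conditions: Et3SiCl, imidazole, CH2Cl2, −20 °C
Reagents that add atoms: chlorotriethylsilane CC[Si](Cl)(CC)CC
Why: Selective silylation: the primary 16-OH reacts with the chlorosilane much faster than the secondary 12-OH next to the quaternary C13.

**Step 10**
Reactants: 17 (12S,13R)-6β,19-bis(TBSO)-9α,13-epoxy-16-(triethylsilyloxy)labd-14-yn-12-ol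
Product: 18 (13R)-6β,19-bis(TBSO)-9α,13-epoxy-16-(triethylsilyloxy)labd-14-yn-12-one
Conditions: DMP, pyridine, CH2Cl2, 0 °C to rt
Reagents that add atoms: none
Why: Oxidation of a secondary alcohol with the hypervalent-iodine reagent DMP: the only free hydroxyl is converted into the C12 ketone under buffered conditions, and the adjacent C13 is quaternary and cannot epimerise.

**Step 11**
Reactants: 18 (13R)-6β,19-bis(TBSO)-9α,13-epoxy-16-(triethylsilyloxy)labd-14-yn-12-one
Product: 19 (13R)-9α,13-epoxy-6β,16,19-trihydroxylabd-14-yn-12-one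
Conditions: HF·pyridine, pyridine/THF, 0 °C to rt
Reagents that add atoms: none
Why: Fluoride-mediated desilylation under acidic buffering: all three silyl ethers are cleaved without base, so the β-hydroxy ketone (16-OH/C12=O) does not undergo retro-aldol loss of C16, and the alkyne and the C13 ether are unaffected.

**Step 12**
Reactants: 19 (13R)-9α,13-epoxy-6β,16,19-trihydroxylabd-14-yn-12-one
Product: 20 (13R)-9α,13:15,16-diepoxy-6β,19-dihydroxylabd-14-en-12-one (CNP0176827.1)
Conditions: Mo(CO)6 (cat.), Et3N, Et2O, hν (350 nm), rt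
Reagents that add atoms: none
Why: Alkynol cycloisomerisation through a molybdenum vinylidene: Mo(CO)5(NEt3) converts the terminal alkyne into a vinylidene whose C15 is attacked by the homopropargylic 16-OH (5-endo closure to the 2,3-dihydrofuran), under amine-buffered conditions that preserve the acid-labile enol ether and leave C13 and the remote 6β- and 19-hydroxyls untouched.

**Compound list**
1 | (+)-marrubiin | C[C@@H]1C[C@@H](O3)[C@H]2[C@@](C)(C3=O)CCC[C@]2(C)[C@@]1(O)CCc1ccoc1 | starting material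
2 | marrubenol (15,16-epoxylabda-13(16),14-diene-6β,9α,19-triol) | C[C@@H]1C[C@@H](O)[C@H]2[C@@](C)(CO)CCC[C@]2(C)[C@@]1(O)CCc1ccoc1 | intermediate
3 | 6β,19-bis(TBSO)-15,16-epoxylabda-13(16),14-dien-9α-ol | C[C@@H]1C[C@@H](O[Si](C)(C)C(C)(C)C)[C@H]2[C@@](C)(CO[Si](C)(C)C(C)(C)C)CCC[C@]2(C)[C@@]1(O)CCc1ccoc1 | intermediate
4 | 6β,19-bis(TBSO)-9α-hydroxy-14,15,16-trinorlabdan-13-oic acid | C[C@@H]1C[C@@H](O[Si](C)(C)C(C)(C)C)[C@H]2[C@@](C)(CO[Si](C)(C)C(C)(C)C)CCC[C@]2(C)[C@@]1(O)CCC(=O)O | intermediate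
5 | 13,9-lactone of 4 (spiro γ-lactone at C9) | C[C@@H]1C[C@@H](O[Si](C)(C)C(C)(C)C)[C@H]2[C@@](C)(CO[Si](C)(C)C(C)(C)C)CCC[C@]2(C)[C@@]12CCC(=O)O2 | intermediate
6 | trimethylsilyl ketene acetal of 5 (9α,13-epoxy-13-(trimethylsilyloxy)-14,15,16-trinorlabd-12-ene) | C[C@@H]1C[C@@H](O[Si](C)(C)C(C)(C)C)[C@H]2[C@@](C)(CO[Si](C)(C)C(C)(C)C)CCC[C@]2(C)[C@@]12CC=C(O[Si](C)(C)C)O2 | intermediate
7 | 6β,19-bis(TBSO)-12-oxo-13,14,15,16-tetranorlabdan-9α-yl trimethylsilyl carbonate | C[C@@H]1C[C@@H](O[Si](C)(C)C(C)(C)C)[C@H]2[C@@](C)(CO[Si](C)(C)C(C)(C)C)CCC[C@]2(C)[C@@]1(OC(=O)O[Si](C)(C)C)CC=O | intermediate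
8 | 6β,19-bis(TBSO)-9α-hydroxy-13,14,15,16-tetranorlabdan-12-al | C[C@@H]1C[C@@H](O[Si](C)(C)C(C)(C)C)[C@H]2[C@@](C)(CO[Si](C)(C)C(C)(C)C)CCC[C@]2(C)[C@@]1(O)CC=O | intermediate
9 | ethyl bromo(triphenyl-λ5-phosphanylidene)acetate | CCOC(=O)C(Br)=P(c1ccccc1)(c1ccccc1)c1ccccc1 | starting material
10 | ethyl (12Z)-13-bromo-6β,19-bis(TBSO)-9α-hydroxy-14,15-dinorlabd-12-en-16-oate | C[C@@H]1C[C@@H](O[Si](C)(C)C(C)(C)C)[C@H]2[C@@](C)(CO[Si](C)(C)C(C)(C)C)CCC[C@]2(C)[C@@]1(O)C/C=C(/C(=O)OCC)Br | intermediate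
11 | ethynyltrimethylsilane | C#C[Si](C)(C)C | starting material
12 | ethyl (12E)-6β,19-bis(TBSO)-9α-hydroxy-15-(trimethylsilyl)labd-12-en-14-yn-16-oate | C[C@@H]1C[C@@H](O[Si](C)(C)C(C)(C)C)[C@H]2[C@@](C)(CO[Si](C)(C)C(C)(C)C)CCC[C@]2(C)[C@@]1(O)C/C=C(/C(=O)OCC)C#C[Si](C)(C)C | intermediate
13 | (12E)-6β,19-bis(TBSO)-15-(trimethylsilyl)labd-12-en-14-yne-9α,16-diol | C[C@@H]1C[C@@H](O[Si](C)(C)C(C)(C)C)[C@H]2[C@@](C)(CO[Si](C)(C)C(C)(C)C)CCC[C@]2(C)[C@@]1(O)C/C=C(/CO)C#C[Si](C)(C)C | intermediate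
14 | (12E)-6β,19-bis(TBSO)labd-12-en-14-yne-9α,16-diol | C[C@@H]1C[C@@H](O[Si](C)(C)C(C)(C)C)[C@H]2[C@@](C)(CO[Si](C)(C)C(C)(C)C)CCC[C@]2(C)[C@@]1(O)C/C=C(/CO)C#C | intermediate
15 | (12S,13S)-6β,19-bis(TBSO)-12,13-epoxylabd-14-yne-9α,16-diol | C[C@@H]1C[C@@H](O[Si](C)(C)C(C)(C)C)[C@H]2[C@@](C)(CO[Si](C)(C)C(C)(C)C)CCC[C@]2(C)[C@@]1(O)C[C@@H]1O[C@]1(CO)C#C | intermediate
16 | (12S,13R)-6β,19-bis(TBSO)-9α,13-epoxylabd-14-yne-12,16-diol | C[C@@H]1C[C@@H](O[Si](C)(C)C(C)(C)C)[C@H]2[C@@](C)(CO[Si](C)(C)C(C)(C)C)CCC[C@]2(C)[C@@]12C[C@H](O)[C@](CO)(C#C)O2 | intermediate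
17 | (12S,13R)-6β,19-bis(TBSO)-9α,13-epoxy-16-(triethylsilyloxy)labd-14-yn-12-ol | C[C@@H]1C[C@@H](O[Si](C)(C)C(C)(C)C)[C@H]2[C@@](C)(CO[Si](C)(C)C(C)(C)C)CCC[C@]2(C)[C@@]12C[C@H](O)[C@](CO[Si](CC)(CC)CC)(C#C)O2 | intermediate
18 | (13R)-6β,19-bis(TBSO)-9α,13-epoxy-16-(triethylsilyloxy)labd-14-yn-12-one | C[C@@H]1C[C@@H](O[Si](C)(C)C(C)(C)C)[C@H]2[C@@](C)(CO[Si](C)(C)C(C)(C)C)CCC[C@]2(C)[C@@]12CC(=O)[C@](CO[Si](CC)(CC)CC)(C#C)O2 | intermediate
19 | (13R)-9α,13-epoxy-6β,16,19-trihydroxylabd-14-yn-12-one | C[C@@H]1C[C@@H](O)[C@H]2[C@@](C)(CO)CCC[C@]2(C)[C@@]12CC(=O)[C@](CO)(C#C)O2 | intermediate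
20 | (13R)-9α,13:15,16-diepoxy-6β,19-dihydroxylabd-14-en-12-one (CNP0176827.1) | C[C@@H]1C[C@@H](O)[C@H]2[C@@](C)(CO)CCC[C@]2(C)[C@@]12CC(=O)[C@]1(C=COC1)O2 | target

**Summary**
Total step count: 12. Longest linear sequence: 12 steps (1 to 20).

**Steps most likely to fail**

Step 8. The oxirane may resist opening at the electron-poor, fully substituted C13, or it may ionise to a free propargylic cation, with loss of stereospecificity at C13 or a hydride shift to a C12 ketone. The fallback sets out from 14 and changes the activation to a cobalt-stabilised cation (Nicholas reaction). The epoxidation stage is run alone with D-(−)-diethyl tartrate to give the (12R,13R)-epoxy alcohol F1. Complexation of the alkyne with Co2(CO)8 gives the hexacarbonyldicobalt complex F2. BF3·OEt2 in CH2Cl2 at −78 °C generates the cobalt-bridged cation, which the 9α-OH should trap in the endo mode with net retention at C13 (double inversion), to give the cyclised complex F3. Oxidative decomplexation with (NH4)2Ce(NO3)6 gives the (12R,13R)-diol F4, the 12-epimer of 16. Silylation as in step 9 gives the 16-O-TES ether F5, and oxidation as in step 10 erases C12 and returns to the route at 18.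

Step 12. The metallated dihydrofuran may undergo β-elimination across C14–C13 with expulsion of the C13–O9 oxygen and aromatisation to a 3-acylfuran, or the amine may induce retro-aldol loss of C16. The fallback sets out from 18 and builds ring D by hydration and dehydration instead. Hydroboration of the terminal alkyne with dicyclohexylborane and oxidation with NaBO3 give the 15-aldehyde F6. AcOH/THF/H2O removes only the triethylsilyl group, and the freed 16-OH closes onto the aldehyde to give the lactol F7. MsCl/Et3N dehydrates the lactol to the bis-TBS ether of the target F8. Bu4NF then returns to the route at 20.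

Step 4. The lactone enolate may be silylated incompletely or on carbon, and the β-hydroxy aldehyde may be over-oxidised or cleaved by retro-aldol reaction during ozonolysis work-up. The fallback sets out from 5 and replaces the ozonolysis by glycol cleavage. Enolate hydroxylation (KN(SiMe3)2, then 2-(phenylsulfonyl)-3-phenyloxaziridine) gives the 12-hydroxy lactone F9. LiAlH4 reduces it to the 9α,12,13-triol F10. NaIO4 cleaves the 12,13-glycol and returns to the route at 8.

**Further compounds**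
F1 | step 8 | (12R,13R)-6β,19-bis(TBSO)-12,13-epoxylabd-14-yne-9α,16-diol | C[C@@H]1C[C@@H](O[Si](C)(C)C(C)(C)C)[C@H]2[C@@](C)(CO[Si](C)(C)C(C)(C)C)CCC[C@]2(C)[C@@]1(O)C[C@H]1O[C@@]1(CO)C#C
F2 | step 8 | Co2(CO)6 complex of the alkyne of F1 | C[C@@H]1C[C@@H](O[Si](C)(C)C(C)(C)C)[C@H]2[C@@](C)(CO[Si](C)(C)C(C)(C)C)CCC[C@]2(C)[C@@]1(O)C[C@H]1O[C@@]1(CO)C23[CH]4[Co]2(=C=O)(=C=O)(=C=O)[Co]34(=C=O)(=C=O)=C=O
F3 | step 8 | Co2(CO)6 complex of the alkyne of F4 | C[C@@H]1C[C@@H](O[Si](C)(C)C(C)(C)C)[C@H]2[C@@](C)(CO[Si](C)(C)C(C)(C)C)CCC[C@]2(C)[C@@]12C[C@@H](O)[C@](CO)(C34[CH]5[Co]3(=C=O)(=C=O)(=C=O)[Co]45(=C=O)(=C=O)=C=O)O2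
F4 | step 8 | (12R,13R)-6β,19-bis(TBSO)-9α,13-epoxylabd-14-yne-12,16-diol | C[C@@H]1C[C@@H](O[Si](C)(C)C(C)(C)C)[C@H]2[C@@](C)(CO[Si](C)(C)C(C)(C)C)CCC[C@]2(C)[C@@]12C[C@@H](O)[C@](CO)(C#C)O2
F5 | step 8 | (12R,13R)-6β,19-bis(TBSO)-9α,13-epoxy-16-(triethylsilyloxy)labd-14-yn-12-ol | C[C@@H]1C[C@@H](O[Si](C)(C)C(C)(C)C)[C@H]2[C@@](C)(CO[Si](C)(C)C(C)(C)C)CCC[C@]2(C)[C@@]12C[C@@H](O)[C@](CO[Si](CC)(CC)CC)(C#C)O2
F6 | step 12 | (13R)-6β,19-bis(TBSO)-9α,13-epoxy-12-oxo-16-(triethylsilyloxy)labdan-15-al | C[C@@H]1C[C@@H](O[Si](C)(C)C(C)(C)C)[C@H]2[C@@](C)(CO[Si](C)(C)C(C)(C)C)CCC[C@]2(C)[C@@]12CC(=O)[C@](CO[Si](CC)(CC)CC)(CC=O)O2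
F7 | step 12 | (13R)-6β,19-bis(TBSO)-9α,13:15,16-diepoxy-15-hydroxylabdan-12-one (lactol, both 15-epimers) | C[C@@H]1C[C@@H](O[Si](C)(C)C(C)(C)C)[C@H]2[C@@](C)(CO[Si](C)(C)C(C)(C)C)CCC[C@]2(C)[C@@]12CC(=O)[C@]1(CC(O)OC1)O2
F8 | step 12 | (13R)-6β,19-bis(TBSO)-9α,13:15,16-diepoxylabd-14-en-12-one | C[C@@H]1C[C@@H](O[Si](C)(C)C(C)(C)C)[C@H]2[C@@](C)(CO[Si](C)(C)C(C)(C)C)CCC[C@]2(C)[C@@]12CC(=O)[C@]1(C=COC1)O2
F9 | step 4 | 6β,19-bis(TBSO)-9α,12-dihydroxy-14,15,16-trinorlabdan-13-oic acid 13,9-lactone (both 12-epimers) | C[C@@H]1C[C@@H](O[Si](C)(C)C(C)(C)C)[C@H]2[C@@](C)(CO[Si](C)(C)C(C)(C)C)CCC[C@]2(C)[C@@]12CC(O)C(=O)O2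
F10 | step 4 | 6β,19-bis(TBSO)-14,15,16-trinorlabdane-9α,12,13-triol (both 12-epimers) | C[C@@H]1C[C@@H](O[Si](C)(C)C(C)(C)C)[C@H]2[C@@](C)(CO[Si](C)(C)C(C)(C)C)CCC[C@]2(C)[C@@]1(O)CC(O)CO
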